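**Conventions.** Decalin carbons carry terpenoid numbers: C1–C10, C11 (methylene on C9), C12 (carbon on C8), C18 (α carbon on C4, the carboxyl carbon of the target), C19 (4β‑methyl), C20 (10β‑methyl). Ring C is the oxygenated six‑membered ring: C1' (bears C11), C2', C3', C4' (bears CH3), C5', C6'. "Drim" names imply 5α‑H, 9α‑H (C11 β) and 10β‑CH3. Ar = 5‑methoxy‑4‑methyl‑2‑(propan‑2‑yloxy)phenyl, bonded through its C1'.

**Remark on the chemistry.** The facial preference of a cinchona phase‑transfer catalyst on a 2‑alkyl quinone monoketal cannot be assigned in advance. It is to be established on the first run of step 23; the pseudoenantiomer that furnishes 30 is then used, the conditions being the same for either.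

## Analysis of the target

The target is a meroterpenoid in which a trans‑fused decalin (rings A and B, a drim‑7‑ene with a carboxyl group on C4) is joined through the C11 methylene to C1' of a cis‑epoxy‑cyclohexene‑1,4‑diol (ring C). Rings A and B hold four stereocentres, two of them quaternary: C4 (β‑CH3, α‑CO2H), C5 (α‑H), C10 (β‑CH3) and C9 (α‑H); read from the SMILES they are 4R,5R,9S,10R. Ring C holds four more (1'S,2'R,3'S,6'R): the oxirane spans C1'–C2', and the C3' and C6' hydroxyls are cis to each other and both on the face opposite the oxirane oxygen. The two sets are separated by the freely rotating C11 methylene, so the decalin cannot be relied on to control ring C and a reagent must do so. Sensitive groups are the trisubstituted oxirane flanked by two allylic alcohols, the C7=C8 alkene (which adds a neighbouring phenol under acid) and the neopentyl carboxylic acid, which is hard to release from simple esters. The hard points are the two quaternary centres C4 and C10 with different oxidation levels on the two C4 substituents, the need for one enantiomer, and a mild late construction of ring C. The route rests on two features: C4, C5, C10 and C9 lie along a farnesyl‑type chain, so that C4–C5 and C9–C10 can be formed together in a chair–chair epoxy‑polyene cyclisation; and ring C is a dearomatised 2,5‑dioxygenated toluene.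

## Retrosynthetic reasoning

**Ring C, reductions and ester.** Target 34 is taken back to its allyl ester 33, and the C3'–H and C6'–H bonds are cut in turn (33 to enone 32, ketal 31, epoxy ketone 30). Hydride reductions are chosen because the oxirane and the adjacent substituents can steer both hydroxyls to the face anti to the oxirane. The ester is cut last in the forward sense under neutral palladium catalysis because the neopentyl acid cannot be freed from an ordinary ester without endangering the epoxy diol.

**Ring C, oxirane and dearomatisation.** The C1'–O and C2'–O bonds of 30 are cut to give dienone monoketal 29, which comes from phenol 28 and that from the isopropyl ether 27. This places all ring C carbons, the methyl group and the C11 link in a cheap arene. Unmasking the C6' oxygen alone fixes which carbon becomes the ketone and which the ketal, and this makes the two enone double bonds of 29 different enough for a regioselective nucleophilic epoxidation at C1'=C2'. The forward epoxidation has to choose one ring face under reagent control.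

**Adjustment of the decalin.** 27 is traced through acid 26, aldehyde 25 and alcohol 24 to silyl ether 23, then to the exocyclic alkene 22 and, by restoring a C3 oxygen via thiocarbonyl derivative 21, to alcohol 20. These are the costs of the key step: the C3 hydroxyl it leaves must be removed, the exocyclic alkene moved to C7=C8, and C18 raised from the alcohol to the acid level.

**Key disconnection.** In 20 the C4–C5 and C9–C10 bonds are cut, opening rings A and B to the acyclic epoxy triene 19. No other cut sets C4, C5, C10 and C9 in one operation from alkene geometry and a single oxirane stereocentre. The allylsilane at C8=C9 makes the termination regiospecific and leaves a defined C8=C12 alkene. The forward reaction must fold the chain chair–chair in one absolute sense and end before the arene or a proton loss can interfere.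

**Oxirane.** The two C–O bonds of the oxirane in 19 are cut to allylic alcohol 17 through epoxy alcohol 18; 17 comes from its silyl ether 16. A Sharpless epoxidation needs the free allylic hydroxyl, is indifferent to the other two alkenes, and sets the only stereocentres that the key step does not create.

**Allylsilane.** In 16 the C8–C12 and C9–C11 bonds are cut across a former triple bond, giving alkyne 7, Grignard reagent 13 (through copper reagent 14 and alkenylcopper 15) and benzylic bromide 12. Syn carbometalation followed by alkylation with retention is the shortest way to a trisubstituted alkene in which CH2Ar is trans to the C7 chain.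

**Chain.** Alkyne 7 is traced through alcohol 6 and silylalkyne 5 to enyne 4, and the C6–C7 bond of 4 is cut to silylpropyne 1 (as its lithio derivative 3) and geranyl bromide 2. The C18 oxygen is introduced by allylic oxidation at the stage of 4, before any allylsilane or benzylic/allylic methylene exists, because both would compete in that oxidation; the price is one temporary silyl ether (7 to 17).

**Arene.** Bromide 12 comes from alcohol 11, aldehyde 10 and salicylaldehyde 9, made by ortho‑formylation of phenol 8. The formyl group can only enter the ortho position not flanked by the methyl group, which is the C1' needed.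

## Alternatives that were turned down

**Alternative 1:** Here the oxirane of ring C is the strategic bond set. The disconnection removes the oxirane oxygen from epoxy ketone acid A1 to give dienone monoketal acid A2. The forward key step is a Weitz–Scheffer epoxidation in which a hydroperoxide anion, ion‑paired with a chiral ammonium cation, adds to C2' of A2 and the C6' enolate closes on oxygen.
- For it: it puts the one problem that no part of the molecule can solve, the configuration of ring C relative to a remote decalin, at the centre of the plan. Regiochemistry follows reliably from the different substitution of the two enone double bonds, and the products are separable diastereomers.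
- Against it: the plan does not say how the 4α‑carboxy drimane of A2 is obtained. Chiral‑pool drimanes lack the C18 oxygen, so rings A and B would need either a remote C–H oxidation or their own synthesis. The free acid of A2 becomes a lipophilic carboxylate under the basic two‑phase conditions and competes with the hydroperoxide for the chiral cation.
- Comparison: on the epoxidation itself this alternative is as strong as the chosen route, which uses the same reaction in step 23 on ester 29. What the chosen strategy offers instead is the part left open here: both quaternary centres, the ring fusion, C9 and the C18 oxygen in one step from achiral acyclic material, with the absolute configuration taken from a catalytic Sharpless epoxidation.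

**Alternative 2:** The disconnection is the C4'=C5' bond of ring C, leading from the protected target A3 back to the acyclic epoxy diene A4 (vinyl on C6', isopropenyl on C3'). The forward key step is ring‑closing metathesis with a second‑generation Grubbs catalyst and loss of ethylene.
- For it: all four ring C stereocentres are set in an open chain by reactions of known sense, a Sharpless epoxidation among them, so no late reduction of uncertain facial selectivity and no aromatic oxidation are needed. The silyl ethers and the silylethyl ester fall together with fluoride. On predictability of ring C stereochemistry it is stronger than the chosen route.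
- Against it: A4 needs a fully substituted oxirane carbon bearing the bulky decalinyl‑methyl group between two differentiated allylic carbinols. That demands a long convergent build with a C–C bond formed next to a neopentyl‑type centre. The decalin acid still has to be made separately. The metathesis must form a trisubstituted alkene from a 1,1‑disubstituted one flanked by silyloxy groups.
- Comparison: ring C alone would cost about as many steps as the whole sequence after the key step in the chosen route, which obtains the ring C carbons from a commercial phenol in four steps and accepts, in exchange, two reductions that may need correction.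

**Alternative 3:** The disconnection cuts C3–C4 and C5–C10 of decalin ester A5. The forward key step is a thermal intramolecular Diels–Alder reaction in which the (E)‑2‑methyl enoate C4=C5 adds across the C10=C1–C2=C3 diene, closing rings A and B at once.
- For it: C18 arrives at the carboxyl oxidation level and no C3 oxygen has to be removed, so it is stronger on redox economy than the chosen route, which spends steps 14 and 15 on deoxygenation and 17 to 19 on oxidation. The conditions are neutral.
- Against it: the dienophile is trisubstituted and the diene terminus C10 is fully substituted, so two quaternary centres form in the cycloaddition. The trans fusion with 4α‑ester requires one particular endo/exo mode that the tether does not clearly enforce. The absolute configuration must be relayed from C8 and C9 centres made beforehand. A5 still needs hydrogenation of C1=C2 and conversion of the C8 silyl ether into the methyl‑bearing C7=C8 alkene with regiochemical risk.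
- Comparison: the chosen cyclisation is stereospecific, its outcome following from alkene geometry and one oxirane centre rather than from small transition‑state energy differences. It pays for this with the redox steps named above.

Key step: step 13

## Route

Step 1
Reactants: 1 1‑(trimethylsilyl)propyne; 2 geranyl bromide
Product: 4 [(5E)‑6,10‑dimethylundeca‑5,9‑dien‑1‑yn‑1‑yl]trimethylsilane, via 3‑lithio‑1‑(trimethylsilyl)propyne 3 (not isolated)
Conditions: n‑BuLi, THF, −78 °C; then 2, −78 °C → rt
Reagents that add atoms: none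
Why: Lithiated 1 is alkylated at its propargylic carbon by the primary allylic bromide (SN2); the silyl group suppresses the allenyl pathway and the (E)‑alkene of 2 is untouched.

Step 2
Reactants: 4
Product: 5 (2E,6E)‑2,6‑dimethyl‑11‑(trimethylsilyl)undeca‑2,6‑dien‑10‑yn‑1‑ol
Conditions: SeO2 (cat.), t‑BuOOH, salicylic acid (cat.), CH2Cl2, 0 °C → rt
Reagents that add atoms: tert‑butyl hydroperoxide CC(C)(C)OO (oxygen source, relayed by catalytic selenium dioxide O=[Se]=O)
Why: Allylic oxidation (ene reaction, then [2,3]‑sigmatropic shift) is fastest at the gem‑dimethyl terminus and takes the methyl group (E) to the chain, which fixes C18 as the (E)‑CH2OH group; the run is stopped at partial conversion to limit enal formation and attack at the inner alkene.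

Step 3
Reactants: 5
Product: 6 (2E,6E)‑2,6‑dimethylundeca‑2,6‑dien‑10‑yn‑1‑ol
Conditions: K2CO3 (cat.), MeOH, rt
Reagents that add atoms: none
Why: Base‑catalysed methanolysis of the alkynyl C–Si bond; alcohol and alkenes are inert.

Step 4
Reactants: 6
Product: 7 tert‑butyl{[(2E,6E)‑2,6‑dimethylundeca‑2,6‑dien‑10‑yn‑1‑yl]oxy}dimethylsilane
Conditions: t‑BuMe2SiCl, imidazole, CH2Cl2, 0 °C → rt
Reagents that add atoms: tert‑butyldimethylsilyl chloride CC(C)(C)[Si](C)(C)Cl
Why: Standard silylation of a primary allylic alcohol; the ether masks the hydroxyl against the organometallic reagents of step 9.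

Step 5
Reactants: 8 4‑methoxy‑3‑methylphenol
Product: 9 2‑hydroxy‑5‑methoxy‑4‑methylbenzaldehyde
Conditions: MgCl2, Et3N, (CH2O)n, MeCN, 80 °C; then HCl (aq)
Reagents that add atoms: paraformaldehyde, as formaldehyde C=O
Why: Magnesium phenoxide‑directed ortho‑formylation (Casnati–Skattebøl); of the two ortho positions only the one not flanked by the methyl group is open, so the aldehyde enters para to CH3 at the future C1'.

Step 6
Reactants: 9
Product: 10 5‑methoxy‑4‑methyl‑2‑(propan‑2‑yloxy)benzaldehyde
Conditions: 2‑bromopropane, K2CO3, DMF, 60 °C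
Reagents that add atoms: 2‑bromopropane CC(C)Br
Why: Williamson ether synthesis on the phenoxide; the isopropyl ether can later be cleaved in the presence of the methyl ether.

Step 7
Reactants: 10
Product: 11 [5‑methoxy‑4‑methyl‑2‑(propan‑2‑yloxy)phenyl]methanol
Conditions: NaBH4, MeOH, 0 °C
Reagents that add atoms: none
Why: Borohydride reduction of an aryl aldehyde.

Step 8
Reactants: 11
Product: 12 1‑(bromomethyl)‑5‑methoxy‑4‑methyl‑2‑(propan‑2‑yloxy)benzene
Conditions: PBr3, Et2O, 0 °C
Reagents that add atoms: phosphorus tribromide BrP(Br)Br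
Why: Bromide displaces the phosphite ester of the benzylic alcohol; the electron‑rich bromide is used at once.

Step 9
Reactants: 13 (trimethylsilyl)methylmagnesium chloride; 7; 12
Product: 16 tert‑butyl({(2E,6E,10Z)‑12‑Ar‑2,6‑dimethyl‑10‑[(trimethylsilyl)methyl]dodeca‑2,6,10‑trien‑1‑yl}oxy)dimethylsilane, via (trimethylsilyl)methylcopper 14 (not isolated), via alkenylcopper adduct 15 (not isolated)
Conditions: 13, CuBr·SMe2, Et2O/Me2S, −30 °C; then 7, 0 °C → rt; then 12, P(OEt)3, DMPU, −20 °C → rt
Reagents that add atoms: none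
Why: Syn carbocupration of the terminal alkyne (Normant reaction) puts the silylmethyl group on the inner carbon C8 and copper on C9 on the same side, and alkenylcopper 15 is alkylated by the benzylic bromide with retention; CH2Ar therefore ends cis to CH2SiMe3 and trans to the C7 chain, the (Z)‑allylsilane needed for an equatorial C9 substituent.

Step 10
Reactants: 16
Product: 17 (2E,6E,10Z)‑12‑Ar‑2,6‑dimethyl‑10‑[(trimethylsilyl)methyl]dodeca‑2,6,10‑trien‑1‑ol
Conditions: Bu4NF, THF, 0 °C
Reagents that add atoms: none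
Why: Fluoride cleaves the primary silyl ether; the allyl–SiMe3 bond is not attacked at 0 °C in the absence of an electrophile.

Step 11
Reactants: 17
Product: 18 [(2S,3S)‑3‑{(3E,7Z)‑9‑Ar‑3‑methyl‑7‑[(trimethylsilyl)methyl]nona‑3,7‑dien‑1‑yl}‑2‑methyloxiran‑2‑yl]methanol
Conditions: Ti(OiPr)4 (cat.), L‑(+)‑diethyl tartrate (cat.), t‑BuOOH, 4 Å molecular sieves, CH2Cl2, −20 °C
Reagents that add atoms: tert‑butyl hydroperoxide CC(C)(C)OO
Why: Sharpless asymmetric epoxidation; only the allylic alcohol binds titanium, so the allylsilane and the C5=C10 alkene stay intact, and with the L‑(+)‑tartrate an (E)‑2‑methyl‑2‑alken‑1‑ol is epoxidised on the face that gives the (2S,3S)‑oxirane, that is (S) at both C3 and C4.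

Step 12
Reactants: 18
Product: 19 tert‑butyl{[(2S,3S)‑3‑{(3E,7Z)‑9‑Ar‑3‑methyl‑7‑[(trimethylsilyl)methyl]nona‑3,7‑dien‑1‑yl}‑2‑methyloxiran‑2‑yl]methoxy}diphenylsilane
Conditions: t‑BuPh2SiCl, imidazole, DMF, 0 °C → rt
Reagents that add atoms: tert‑butyldiphenylsilyl chloride CC(C)(C)[Si](Cl)(c1ccccc1)c1ccccc1
Why: Silylation of the primary epoxy alcohol; the bulky, weakly basic ether tolerates the Lewis acid of step 13 and keeps the C18 oxygen distinct from the C3 hydroxyl formed there.

Step 13
Reactants: 19
Product: 20 11‑Ar‑18‑[(tert‑butyldiphenylsilyl)oxy]drim‑8(12)‑en‑3β‑ol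
Conditions: MeAlCl2 (hexane), CH2Cl2, −78 °C; then pH 7 phosphate buffer
Reagents that add atoms: none
Why: MeAlCl2 binds the oxirane oxygen and the C4–O bond breaks at the tertiary carbon while the C5=C10 alkene attacks C4 from the rear, so ionisation and C4–C5 bond formation are concerted, with inversion at C4 and retention at C3; the closest known reaction class is the cationic epoxy‑polyene cyclisation of the Stork–Eschenmoser type with an allylsilane terminator. Ring A closes in a 6‑endo mode with the C3–C4 oxirane bond inside the new ring, and the C10 cation is captured by C9 of the allylsilane in a second 6‑endo closure that forms ring B; the C8 cation, stabilised by the β‑silicon, loses the silyl group to chloride and leaves only the C8=C12 alkene. Both rings form from a chair–chair folded chain: C4 is set by the inversion, the (E)‑CH2OSi group becoming the equatorial 4α substituent and the methyl the axial 4β one; C5 and C10 are set by anti addition across the (E)‑C5=C10 alkene, which gives the trans fusion (5α‑H, 10β‑CH3); C9 is set by the (Z)‑allylsilane, whose CH2Ar group is trans to C7 and so becomes equatorial (9β). The absolute sense of folding is fixed by the (3S) oxirane carbon, whose oxygen must be anti to the attacking alkene and ends as the equatorial 3β‑hydroxyl. The step needs initiation at the oxirane only and termination faster than proton loss or arene attack; the first is secured by a Lewis acid that also destroys stray protons as methane, the second by the nucleophilic allylsilane and by silicon loss being faster than addition of the arene to C8. Buffer hydrolyses the aluminium alkoxide.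

Step 14
Reactants: 20
Product: 21 O‑{11‑Ar‑18‑[(tert‑butyldiphenylsilyl)oxy]drim‑8(12)‑en‑3β‑yl} 1H‑imidazole‑1‑carbothioate
Conditions: 1,1'‑thiocarbonyldiimidazole, DMAP (cat.), ClCH2CH2Cl, 80 °C
Reagents that add atoms: 1,1'‑thiocarbonyldiimidazole S=C(n1ccnc1)n1ccnc1
Why: Thioacylation of the hindered equatorial C3 alcohol under neutral conditions, which avoids base‑induced 1,3‑migration of the neighbouring silyl group.

Step 15
Reactants: 21
Product: 22 tert‑butyl{[11‑Ar‑drim‑8(12)‑en‑18‑yl]oxy}diphenylsilane
Conditions: Bu3SnH, AIBN (cat.), toluene, 110 °C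
Reagents that add atoms: none
Why: Barton–McCombie deoxygenation: the stannyl radical adds to C=S, the C3–O bond fragments and the secondary radical takes hydrogen from the tin hydride; C3 becomes CH2 and no stereocentre is touched.

Step 16
Reactants: 22
Product: 23 tert‑butyl{[11‑Ar‑drim‑7‑en‑18‑yl]oxy}diphenylsilane
Conditions: RhCl3·3H2O (cat.), EtOH, 78 °C
Reagents that add atoms: none
Why: Rhodium hydride addition–elimination moves the exocyclic C8=C12 bond into the ring; the accessible C7 hydrogens are removed in preference to the hindered C9–H next to quaternary C10, giving the trisubstituted C7=C8 alkene and leaving C9 intact.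

Step 17
Reactants: 23
Product: 24 11‑Ar‑drim‑7‑en‑18‑ol
Conditions: Bu4NF, THF, 50 °C
Reagents that add atoms: none
Why: Fluoride cleavage of the neopentyl silyl ether, which needs gentle warming.

Step 18
Reactants: 24
Product: 25 11‑Ar‑drim‑7‑en‑18‑al
Conditions: Dess–Martin periodinane, CH2Cl2, rt
Reagents that add atoms: none
Why: Dess–Martin oxidation of the hindered primary alcohol; the aldehyde cannot epimerise because its α‑carbon is quaternary.

Step 19
Reactants: 25
Product: 26 11‑Ar‑drim‑7‑en‑18‑oic acid
Conditions: NaClO2, NaH2PO4, 2‑methyl‑2‑butene, t‑BuOH/H2O, rt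
Reagents that add atoms: sodium chlorite [Na+].[O-]Cl=O
Why: Pinnick oxidation; 2‑methyl‑2‑butene scavenges HOCl and so protects the C7=C8 alkene and the electron‑rich arene.

Step 20
Reactants: 26
Product: 27 prop‑2‑en‑1‑yl 11‑Ar‑drim‑7‑en‑18‑oate
Conditions: allyl bromide, K2CO3, DMF, rt
Reagents that add atoms: allyl bromide C=CCBr
Why: O‑Alkylation of the carboxylate is insensitive to the neopentyl hindrance at C4; the allyl ester keeps a carboxylate out of the phase‑transfer step 23 and can be removed under neutral conditions.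

Step 21
Reactants: 27
Product: 28 prop‑2‑en‑1‑yl 11‑(2‑hydroxy‑5‑methoxy‑4‑methylphenyl)drim‑7‑en‑18‑oate
Conditions: BCl3, CH2Cl2, −78 °C; then NaHCO3 (aq)
Reagents that add atoms: none
Why: BCl3 cleaves the secondary isopropyl aryl ether much faster than the methyl ether; low temperature and a basic quench keep the freed phenol from adding across C7=C8.

Step 22
Reactants: 28
Product: 29 prop‑2‑en‑1‑yl 11‑(3,3‑dimethoxy‑4‑methyl‑6‑oxocyclohexa‑1,4‑dien‑1‑yl)drim‑7‑en‑18‑oate
Conditions: PhI(OAc)2, MeOH, 0 °C
Reagents that add atoms: methanol CO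
Why: Oxidative dearomatisation of a para‑methoxyphenol with a hypervalent iodine reagent; methanol is captured at C3', para to the phenol oxygen, so C6' becomes the ketone and C3' the dimethyl ketal.

Step 23
Reactants: 29
Product: 30 prop‑2‑en‑1‑yl 11‑[(1R,6S)‑5,5‑dimethoxy‑4‑methyl‑2‑oxo‑7‑oxabicyclo[4.1.0]hept‑3‑en‑1‑yl]drim‑7‑en‑18‑oate
Conditions: t‑BuOOH, N‑benzylcinchonidinium or N‑benzylcinchoninium chloride (10 mol%, the pseudoenantiomer chosen for 1'R,2'S), NaOH (aq), toluene, 0 °C
Reagents that add atoms: tert‑butyl hydroperoxide CC(C)(C)OO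
Why: Weitz–Scheffer epoxidation under chiral phase‑transfer catalysis: the hydroperoxide anion, paired with the cinchona ammonium ion, adds to the unsubstituted β‑carbon C2' of the C1'=C2' enone (the C4'=C5' enone is β,β‑disubstituted and slower) and the enolate closes on oxygen; the catalyst selects the ring face, and because the decalin is one enantiomer the two possible epoxides are separable diastereomers.

Step 24
Reactants: 30
Product: 31 prop‑2‑en‑1‑yl 11‑[(1S,2R,6S)‑2‑hydroxy‑5,5‑dimethoxy‑4‑methyl‑7‑oxabicyclo[4.1.0]hept‑3‑en‑1‑yl]drim‑7‑en‑18‑oate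
Conditions: NaBH4, CeCl3·7H2O, MeOH, −78 °C
Reagents that add atoms: none
Why: Luche reduction gives 1,2‑addition only; hydride is expected to reach C6' from the face of the oxirane oxygen, because the other face is covered by the C11–decalin substituent on the adjacent quaternary C1', so the hydroxyl ends anti to the oxirane (6'R).

Step 25
Reactants: 31
Product: 32 prop‑2‑en‑1‑yl 11‑[(1S,2R,6S)‑2‑hydroxy‑4‑methyl‑5‑oxo‑7‑oxabicyclo[4.1.0]hept‑3‑en‑1‑yl]drim‑7‑en‑18‑oate
Conditions: TsOH·H2O (cat.), acetone/H2O, 0 °C → rt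
Reagents that add atoms: water O
Why: Acid‑catalysed hydrolysis of the allylic dimethyl ketal through an oxocarbenium ion stabilised by C4'=C5'; the oxirane carbons are flanked by oxygen‑bearing carbons and resist ionisation.

Step 26
Reactants: 32
Product: 33 prop‑2‑en‑1‑yl 11‑[(1S,2R,5S,6R)‑2,5‑dihydroxy‑4‑methyl‑7‑oxabicyclo[4.1.0]hept‑3‑en‑1‑yl]drim‑7‑en‑18‑oate
Conditions: NaBH4, CeCl3·7H2O, MeOH, −78 °C
Reagents that add atoms: none
Why: Second Luche reduction, 1,2‑selective on the enone; hydride attack syn to the oxirane oxygen, the usual course for 5,6‑epoxycyclohex‑2‑enones under these conditions, places the C3' hydroxyl anti to the oxirane and cis to the C6' hydroxyl (3'S).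

Step 27
Reactants: 33
Product: 34 11‑[(1S,2R,5S,6R)‑2,5‑dihydroxy‑4‑methyl‑7‑oxabicyclo[4.1.0]hept‑3‑en‑1‑yl]drim‑7‑en‑18‑oic acid (CNP0358222.2)
Conditions: Pd(PPh3)4 (cat.), TolSO2Na, THF/MeOH, rt; then NaH2PO4 (aq)
Reagents that add atoms: none
Why: Tsuji–Trost deallylation: zerovalent palladium ionises the allyl ester and the sulfinate traps the π‑allyl complex, so the hindered acid is released without base or acid that could open the oxirane.

## Compound list

1 | 1‑(trimethylsilyl)propyne | CC#C[Si](C)(C)C | starting material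
2 | geranyl bromide, (2E)‑1‑bromo‑3,7‑dimethylocta‑2,6‑diene | CC(C)=CCC/C(C)=C/CBr | starting material
3 | 3‑lithio‑1‑(trimethylsilyl)propyne | [Li]CC#C[Si](C)(C)C | intermediate
4 | [(5E)‑6,10‑dimethylundeca‑5,9‑dien‑1‑yn‑1‑yl]trimethylsilane | CC(C)=CCC/C(C)=C/CCC#C[Si](C)(C)C | intermediate
5 | (2E,6E)‑2,6‑dimethyl‑11‑(trimethylsilyl)undeca‑2,6‑dien‑10‑yn‑1‑ol | C[Si](C)(C)C#CCC/C=C(\C)CC/C=C(\C)CO | intermediate
6 | (2E,6E)‑2,6‑dimethylundeca‑2,6‑dien‑10‑yn‑1‑ol | C#CCC/C=C(\C)CC/C=C(\C)CO | intermediate
7 | tert‑butyl{[(2E,6E)‑2,6‑dimethylundeca‑2,6‑dien‑10‑yn‑1‑yl]oxy}dimethylsilane | C#CCC/C=C(\C)CC/C=C(\C)CO[Si](C)(C)C(C)(C)C | intermediate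
8 | 4‑methoxy‑3‑methylphenol | COc1ccc(O)cc1C | starting material
9 | 2‑hydroxy‑5‑methoxy‑4‑methylbenzaldehyde | COc1cc(C=O)c(O)cc1C | intermediate
10 | 5‑methoxy‑4‑methyl‑2‑(propan‑2‑yloxy)benzaldehyde | COc1cc(C=O)c(OC(C)C)cc1C | intermediate
11 | [5‑methoxy‑4‑methyl‑2‑(propan‑2‑yloxy)phenyl]methanol | COc1cc(CO)c(OC(C)C)cc1C | intermediate
12 | 1‑(bromomethyl)‑5‑methoxy‑4‑methyl‑2‑(propan‑2‑yloxy)benzene | COc1cc(CBr)c(OC(C)C)cc1C | intermediate
13 | (trimethylsilyl)methylmagnesium chloride | C[Si](C)(C)C[Mg]Cl | starting material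
14 | [(trimethylsilyl)methyl]copper (as its MgBrCl complex) | C[Si](C)(C)C[Cu] | intermediate
15 | [(1Z,5E,9E)‑11‑[(tert‑butyldimethylsilyl)oxy]‑6,10‑dimethyl‑2‑[(trimethylsilyl)methyl]undeca‑1,5,9‑trien‑1‑yl]copper | [Cu]/C=C(C[Si](C)(C)C)/CC/C=C(\C)CC/C=C(\C)CO[Si](C)(C)C(C)(C)C | intermediate
16 | tert‑butyl({(2E,6E,10Z)‑12‑[5‑methoxy‑4‑methyl‑2‑(propan‑2‑yloxy)phenyl]‑2,6‑dimethyl‑10‑[(trimethylsilyl)methyl]dodeca‑2,6,10‑trien‑1‑yl}oxy)dimethylsilane | COc1cc(C/C=C(C[Si](C)(C)C)/CC/C=C(\C)CC/C=C(\C)CO[Si](C)(C)C(C)(C)C)c(OC(C)C)cc1C | intermediate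
17 | (2E,6E,10Z)‑12‑[5‑methoxy‑4‑methyl‑2‑(propan‑2‑yloxy)phenyl]‑2,6‑dimethyl‑10‑[(trimethylsilyl)methyl]dodeca‑2,6,10‑trien‑1‑ol | COc1cc(C/C=C(C[Si](C)(C)C)/CC/C=C(\C)CC/C=C(\C)CO)c(OC(C)C)cc1C | intermediate
18 | [(2S,3S)‑3‑{(3E,7Z)‑9‑[5‑methoxy‑4‑methyl‑2‑(propan‑2‑yloxy)phenyl]‑3‑methyl‑7‑[(trimethylsilyl)methyl]nona‑3,7‑dien‑1‑yl}‑2‑methyloxiran‑2‑yl]methanol | COc1cc(C/C=C(C[Si](C)(C)C)/CC/C=C(\C)CC[C@@H]2O[C@@]2(C)CO)c(OC(C)C)cc1C | intermediate
19 | tert‑butyldiphenylsilyl ether of 18 (cyclisation precursor) | COc1cc(C/C=C(C[Si](C)(C)C)/CC/C=C(\C)CC[C@@H]2O[C@@]2(C)CO[Si](c3ccccc3)(c3ccccc3)C(C)(C)C)c(OC(C)C)cc1C | intermediate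
20 | 11‑Ar‑18‑[(tert‑butyldiphenylsilyl)oxy]drim‑8(12)‑en‑3β‑ol (4α‑CH2OSi, 4β‑CH3, 5α‑H, 9α‑H, 10β‑CH3) | COc1cc(C[C@H]2C(=C)CC[C@@H]3[C@]2(C)CC[C@H](O)[C@@]3(C)CO[Si](c4ccccc4)(c4ccccc4)C(C)(C)C)c(OC(C)C)cc1C | intermediate
21 | O‑{11‑Ar‑18‑[(tert‑butyldiphenylsilyl)oxy]drim‑8(12)‑en‑3β‑yl} 1H‑imidazole‑1‑carbothioate | COc1cc(C[C@H]2C(=C)CC[C@@H]3[C@]2(C)CC[C@H](OC(=S)n4ccnc4)[C@@]3(C)CO[Si](c4ccccc4)(c4ccccc4)C(C)(C)C)c(OC(C)C)cc1C | intermediate
22 | tert‑butyl{[11‑Ar‑drim‑8(12)‑en‑18‑yl]oxy}diphenylsilane | COc1cc(C[C@H]2C(=C)CC[C@@H]3[C@]2(C)CCC[C@@]3(C)CO[Si](c4ccccc4)(c4ccccc4)C(C)(C)C)c(OC(C)C)cc1C | intermediate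
23 | tert‑butyl{[11‑Ar‑drim‑7‑en‑18‑yl]oxy}diphenylsilane | COc1cc(C[C@H]2C(C)=CC[C@@H]3[C@]2(C)CCC[C@@]3(C)CO[Si](c4ccccc4)(c4ccccc4)C(C)(C)C)c(OC(C)C)cc1C | intermediate
24 | 11‑Ar‑drim‑7‑en‑18‑ol | COc1cc(C[C@H]2C(C)=CC[C@@H]3[C@]2(C)CCC[C@@]3(C)CO)c(OC(C)C)cc1C | intermediate
25 | 11‑Ar‑drim‑7‑en‑18‑al | COc1cc(C[C@H]2C(C)=CC[C@@H]3[C@]2(C)CCC[C@@]3(C)C=O)c(OC(C)C)cc1C | intermediate
26 | 11‑Ar‑drim‑7‑en‑18‑oic acid | COc1cc(C[C@H]2C(C)=CC[C@@H]3[C@]2(C)CCC[C@@]3(C)C(=O)O)c(OC(C)C)cc1C | intermediate
27 | prop‑2‑en‑1‑yl 11‑Ar‑drim‑7‑en‑18‑oate | COc1cc(C[C@H]2C(C)=CC[C@@H]3[C@]2(C)CCC[C@@]3(C)C(=O)OCC=C)c(OC(C)C)cc1C | intermediate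
28 | prop‑2‑en‑1‑yl 11‑(2‑hydroxy‑5‑methoxy‑4‑methylphenyl)drim‑7‑en‑18‑oate | COc1cc(C[C@H]2C(C)=CC[C@@H]3[C@]2(C)CCC[C@@]3(C)C(=O)OCC=C)c(O)cc1C | intermediate
29 | prop‑2‑en‑1‑yl 11‑(3,3‑dimethoxy‑4‑methyl‑6‑oxocyclohexa‑1,4‑dien‑1‑yl)drim‑7‑en‑18‑oate | CC1=CC(=O)C(C[C@H]2C(C)=CC[C@@H]3[C@]2(C)CCC[C@@]3(C)C(=O)OCC=C)=CC1(OC)OC | intermediate
30 | prop‑2‑en‑1‑yl 11‑[(1R,6S)‑5,5‑dimethoxy‑4‑methyl‑2‑oxo‑7‑oxabicyclo[4.1.0]hept‑3‑en‑1‑yl]drim‑7‑en‑18‑oate (1'R,2'S) | CC1=CC(=O)[C@]2(C[C@H]3C(C)=CC[C@@H]4[C@]3(C)CCC[C@@]4(C)C(=O)OCC=C)O[C@@H]2C1(OC)OC | intermediate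
31 | prop‑2‑en‑1‑yl 11‑[(1S,2R,6S)‑2‑hydroxy‑5,5‑dimethoxy‑4‑methyl‑7‑oxabicyclo[4.1.0]hept‑3‑en‑1‑yl]drim‑7‑en‑18‑oate (C6' hydroxyl anti to the oxirane) | CC1=C[C@@H](O)[C@]2(C[C@H]3C(C)=CC[C@@H]4[C@]3(C)CCC[C@@]4(C)C(=O)OCC=C)O[C@@H]2C1(OC)OC | intermediate
32 | prop‑2‑en‑1‑yl 11‑[(1S,2R,6S)‑2‑hydroxy‑4‑methyl‑5‑oxo‑7‑oxabicyclo[4.1.0]hept‑3‑en‑1‑yl]drim‑7‑en‑18‑oate | CC1=C[C@@H](O)[C@]2(C[C@H]3C(C)=CC[C@@H]4[C@]3(C)CCC[C@@]4(C)C(=O)OCC=C)O[C@@H]2C1=O | intermediate
33 | prop‑2‑en‑1‑yl 11‑[(1S,2R,5S,6R)‑2,5‑dihydroxy‑4‑methyl‑7‑oxabicyclo[4.1.0]hept‑3‑en‑1‑yl]drim‑7‑en‑18‑oate | CC1=C[C@@H](O)[C@]2(C[C@H]3C(C)=CC[C@@H]4[C@]3(C)CCC[C@@]4(C)C(=O)OCC=C)O[C@@H]2[C@H]1O | intermediate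
34 | 11‑[(1S,2R,5S,6R)‑2,5‑dihydroxy‑4‑methyl‑7‑oxabicyclo[4.1.0]hept‑3‑en‑1‑yl]drim‑7‑en‑18‑oic acid, (4R,5R,9S,10R,1'S,2'R,3'S,6'R), CNP0358222.2 | CC1=C[C@@H](O)[C@]2(C[C@H]3C(C)=CC[C@@H]4[C@]3(C)CCC[C@@]4(C)C(=O)O)O[C@@H]2[C@H]1O | target

## Step count and least certain steps

Total step count: 27. Longest linear sequence: 23 steps (steps 1–4 and 9–27); steps 5–8 form the four‑step arene branch.

**Step 13 (key step).** The cascade may be interrupted. The silyloxymethyl group on C4 withdraws electron density and slows ionisation there, so a 1,2‑hydride shift from C3 (ketone formation) can compete. After ring A has closed, the C10 cation may also lose a proton or be captured by the C3 alkoxide as a bridged ether before the allylsilane reacts. The fallback changes from cationic to radical initiation, which is not slowed by the β‑oxygen, and needs a methyl‑substituted terminating alkene in place of the allylsilane. It sets out from alkyne 7. Zirconium‑catalysed carboalumination (Me3Al, Cp2ZrCl2) and iodination give tert‑butyl{[(2E,6E,10E)‑11‑iodo‑2,6,10‑trimethylundeca‑2,6,10‑trien‑1‑yl]oxy}dimethylsilane F1. Bromide 12 is converted with Zn and LiCl into [5‑methoxy‑4‑methyl‑2‑(propan‑2‑yloxy)benzyl]zinc bromide F2, and Negishi coupling under Pd(PPh3)4 gives the triene silyl ether F3. Bu4NF gives the (2E,6E,10E)‑12‑Ar‑2,6,10‑trimethyldodeca‑2,6,10‑trien‑1‑ol F4, Sharpless epoxidation with the L‑(+)‑tartrate gives the (2S,3S)‑epoxy alcohol F5, and silylation gives its tert‑butyldiphenylsilyl ether F6. Trivalent titanium (Cp2TiCl2 cat., Mn, Me3SiCl, 2,4,6‑collidine, THF; then K2CO3, MeOH) opens the oxirane homolytically at C4; two 6‑endo radical closures and β‑hydride elimination from the C8 alkyltitanium should give the exocyclic alkene, and the fallback comes back to the route at 20.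

**Step 9.** The silylmethyl group transfers slowly from copper, and the hindered alkenylcopper 15 may be alkylated incompletely while the electron‑rich benzylic bromide is consumed by reductive homocoupling. The fallback separates the two bond formations. It sets out from 7 and 12: 15 is formed as in the route and quenched with iodine to give tert‑butyl{[(2E,6E,10Z)‑11‑iodo‑2,6‑dimethyl‑10‑[(trimethylsilyl)methyl]undeca‑2,6,10‑trien‑1‑yl]oxy}dimethylsilane F7. This is joined to the benzylzinc bromide F2 by Negishi coupling with zerovalent palladium (Pd(PPh3)4, THF), with retention of alkene geometry, and the fallback returns to the route at 16.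

**Step 16.** The alkene may migrate past C7=C8 into the tetrasubstituted C8=C9 position, which would erase the C9 stereocentre, or the isomerisation may stop short. The fallback fixes the alkene position by enolate regiochemistry. It sets out from 22: Lemieux–Johnson cleavage (OsO4 cat., NaIO4, 2,6‑lutidine) gives 11‑Ar‑18‑[(tert‑butyldiphenylsilyl)oxy]‑12‑nordriman‑8‑one F8. Kinetic deprotonation at the unhindered C7 (KN(SiMe3)2, −78 °C) and trapping with PhNTf2 give the 12‑nordrim‑7‑en‑8‑yl trifluoromethanesulfonate F9. Palladium‑catalysed methylation (MeZnCl, Pd(PPh3)4) installs C12 and the fallback returns at 23.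

**Step 23.** Facial selectivity may be poor, because ion‑pair recognition of a 2‑alkyl quinone monoketal carrying a large lipophilic substituent is not predictable. The fallback gives up reagent control. It sets out from 29, which is epoxidised with t‑BuOOH and DBU to a mixture of 30 and its (1'S,2'R)‑epoxide diastereomer F10; these are separated by chromatography, which is possible because the decalin makes them diastereomers. F10 is recycled: SmI2 (THF/MeOH, −78 °C) cleaves the C1'–O bond to the β‑hydroxy ketone F11, and MsCl/Et3N dehydrates it back to 29. The fallback rejoins the route at 30.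

**Step 24.** Hydride may be delivered to the face anti to the oxirane oxygen (the Felkin–Anh sense), giving the syn epoxy alcohol.

**Step 26.** Hydride may attack C3' from the face anti to the oxirane oxygen, giving the trans‑1,4‑diol. The fallback sets out from 32, carries the wrong diol, the C3' epimer of 33, F12, into a Mitsunobu reaction with 4‑nitrobenzoic acid, and relies on site selectivity: the C3' carbinol lies next to an oxirane CH, whereas the C6' carbinol is shielded by the fully substituted C1' and its decalinyl‑methyl group. The resulting 3'‑O‑(4‑nitrobenzoyl) derivative of 33, F13, is cleaved with K2CO3/MeOH and the fallback returns at 33.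

## Further compounds

F1 | step 13 | tert‑butyl{[(2E,6E,10E)‑11‑iodo‑2,6,10‑trimethylundeca‑2,6,10‑trien‑1‑yl]oxy}dimethylsilane | I/C=C(C)/CC/C=C(\C)CC/C=C(\C)CO[Si](C)(C)C(C)(C)C
F2 | step 13 | [5‑methoxy‑4‑methyl‑2‑(propan‑2‑yloxy)benzyl]zinc bromide | COc1cc(C[Zn]Br)c(OC(C)C)cc1C
F3 | step 13 | tert‑butyl({(2E,6E,10E)‑12‑Ar‑2,6,10‑trimethyldodeca‑2,6,10‑trien‑1‑yl}oxy)dimethylsilane | COc1cc(C/C=C(C)/CC/C=C(\C)CC/C=C(\C)CO[Si](C)(C)C(C)(C)C)c(OC(C)C)cc1C
F4 | step 13 | (2E,6E,10E)‑12‑Ar‑2,6,10‑trimethyldodeca‑2,6,10‑trien‑1‑ol | COc1cc(C/C=C(C)/CC/C=C(\C)CC/C=C(\C)CO)c(OC(C)C)cc1C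
F5 | step 13 | [(2S,3S)‑3‑{(3E,7E)‑9‑Ar‑3,7‑dimethylnona‑3,7‑dien‑1‑yl}‑2‑methyloxiran‑2‑yl]methanol | COc1cc(C/C=C(C)/CC/C=C(\C)CC[C@@H]2O[C@@]2(C)CO)c(OC(C)C)cc1C
F6 | step 13 | tert‑butyl{[(2S,3S)‑3‑{(3E,7E)‑9‑Ar‑3,7‑dimethylnona‑3,7‑dien‑1‑yl}‑2‑methyloxiran‑2‑yl]methoxy}diphenylsilane | COc1cc(C/C=C(C)/CC/C=C(\C)CC[C@@H]2O[C@@]2(C)CO[Si](c3ccccc3)(c3ccccc3)C(C)(C)C)c(OC(C)C)cc1C
F7 | step 9 | tert‑butyl{[(2E,6E,10Z)‑11‑iodo‑2,6‑dimethyl‑10‑[(trimethylsilyl)methyl]undeca‑2,6,10‑trien‑1‑yl]oxy}dimethylsilane | I/C=C(C[Si](C)(C)C)/CC/C=C(\C)CC/C=C(\C)CO[Si](C)(C)C(C)(C)C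
F8 | step 16 | 11‑Ar‑18‑[(tert‑butyldiphenylsilyl)oxy]‑12‑nordriman‑8‑one | COc1cc(C[C@H]2C(=O)CC[C@@H]3[C@]2(C)CCC[C@@]3(C)CO[Si](c4ccccc4)(c4ccccc4)C(C)(C)C)c(OC(C)C)cc1C
F9 | step 16 | 11‑Ar‑18‑[(tert‑butyldiphenylsilyl)oxy]‑12‑nordrim‑7‑en‑8‑yl trifluoromethanesulfonate | COc1cc(C[C@H]2C(OS(=O)(=O)C(F)(F)F)=CC[C@@H]3[C@]2(C)CCC[C@@]3(C)CO[Si](c4ccccc4)(c4ccccc4)C(C)(C)C)c(OC(C)C)cc1C
F10 | step 23 | prop‑2‑en‑1‑yl 11‑[(1S,6R)‑5,5‑dimethoxy‑4‑methyl‑2‑oxo‑7‑oxabicyclo[4.1.0]hept‑3‑en‑1‑yl]drim‑7‑en‑18‑oate (oxirane diastereomer of 30) | CC1=CC(=O)[C@@]2(C[C@H]3C(C)=CC[C@@H]4[C@]3(C)CCC[C@@]4(C)C(=O)OCC=C)O[C@H]2C1(OC)OC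
F11 | step 23 | prop‑2‑en‑1‑yl 11‑[(2R)‑2‑hydroxy‑3,3‑dimethoxy‑4‑methyl‑6‑oxocyclohex‑4‑en‑1‑yl]drim‑7‑en‑18‑oate (mixture at C1') | CC1=CC(=O)C(C[C@H]2C(C)=CC[C@@H]3[C@]2(C)CCC[C@@]3(C)C(=O)OCC=C)[C@@H](O)C1(OC)OC
F12 | step 26 | C3' epimer of 33 (trans‑1,4‑diol) | CC1=C[C@@H](O)[C@]2(C[C@H]3C(C)=CC[C@@H]4[C@]3(C)CCC[C@@]4(C)C(=O)OCC=C)O[C@@H]2[C@@H]1O
F13 | step 26 | 3'‑O‑(4‑nitrobenzoyl) derivative of 33 | CC1=C[C@@H](O)[C@]2(C[C@H]3C(C)=CC[C@@H]4[C@]3(C)CCC[C@@]4(C)C(=O)OCC=C)O[C@@H]2[C@H]1OC(=O)c5ccc(cc5)[N+](=O)[O-]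
A1 | alternative 1 | 11‑[(1R,6S)‑5,5‑dimethoxy‑4‑methyl‑2‑oxo‑7‑oxabicyclo[4.1.0]hept‑3‑en‑1‑yl]drim‑7‑en‑18‑oic acid | COC1(OC)[C@H]2O[C@@]2(C[C@H]3C(C)=CC[C@@H]4[C@]3(C)CCC[C@@]4(C)C(=O)O)C(=O)C=C1C
A2 | alternative 1 | 11‑(3,3‑dimethoxy‑4‑methyl‑6‑oxocyclohexa‑1,4‑dien‑1‑yl)drim‑7‑en‑18‑oic acid | COC1(OC)C=C(C[C@H]2C(C)=CC[C@@H]3[C@]2(C)CCC[C@@]3(C)C(=O)O)C(=O)C=C1C
A3 | alternative 2 | 2‑(trimethylsilyl)ethyl ester of the target with both hydroxyls as tert‑butyldimethylsilyl ethers | CC1=C[C@@H](O[Si](C)(C)C(C)(C)C)[C@]2(C[C@H]3C(C)=CC[C@@H]4[C@]3(C)CCC[C@@]4(C)C(=O)OCC[Si](C)(C)C)O[C@@H]2[C@H]1O[Si](C)(C)C(C)(C)C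
A4 | alternative 2 | acyclic epoxy diene with vinyl on C6' and isopropenyl on C3', both carbinols as tert‑butyldimethylsilyl ethers, 2‑(trimethylsilyl)ethyl ester | C=C[C@@H](O[Si](C)(C)C(C)(C)C)[C@]1(C[C@H]2C(C)=CC[C@@H]3[C@]2(C)CCC[C@@]3(C)C(=O)OCC[Si](C)(C)C)O[C@@H]1[C@@H](O[Si](C)(C)C(C)(C)C)C(C)=C
A5 | alternative 3 | methyl ester of the trans‑fused 1‑ene decalin with C8 tert‑butyldimethylsilyl ether and C9 CH2Ar | COc1cc(C[C@H]2[C@H](O[Si](C)(C)C(C)(C)C)CC[C@@H]3[C@]2(C)C=CC[C@@]3(C)C(=O)OC)c(OC(C)C)cc1C
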